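Ring numbering: C1 carries C7, C2 Br, C3 the free OH (O3), C4 the sulfated oxygen (O4), C5 and C6 Br. O7 is the benzylic oxygen.
Retrosynthetic cuts: O7–S and O4–S first, then C5–Br and C6–Br, and last C1–C7 together with C2–Br.
Enabling feature: on the single benzene ring, C7 (on C1) and Br (on C2) are ortho neighbours, and O3 on C3 stands directly beside C2. A C1≡C2 aryne flanked by a C3 alkoxy group leaves exactly this pattern when it accepts a carbon nucleophile at C1 and then Br+ at C2.
Forward: 3,4-dimethoxyphenol is iodinated at C2 and sulfonylated at O1, the aryne step sets C1–C7 and C2–Br, and C7 is raised to the aldehyde. The crowded O3 methyl ether is then cleaved alone, C5 and C6 are brominated, O3 is parked as a mesylate, O4 is freed and sulfated, C7 is reduced, O7 is sulfated and O3 is released.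
No ring is formed (the arene is bought) and the target has no stereocentre, so no stereocontrol is needed.
Key step: step 6

Assumption: the target is drawn as the free bis(hydrogen sulfate). Sulfate monoesters 23–26 are written in that acid form but would be handled as sodium or tetrabutylammonium salts, with a final cation exchange giving the acid form.

Step 1
Reactants: 1 3,4-dimethoxyphenol
Product: 2 1,2-dimethoxy-4-(methoxymethoxy)benzene
Conditions: MOMCl, i-Pr2NEt, CH2Cl2, 0 °C → rt
Reagents that add atoms: chloromethyl methyl ether, COCCl
Why: O-alkylation of the phenol (acetal protection) installs a group that is inert to butyllithium and is a strong director for ortho-lithiation.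

Step 2
Reactants: 2 1,2-dimethoxy-4-(methoxymethoxy)benzene
Product: 4 2-iodo-3,4-dimethoxy-1-(methoxymethoxy)benzene, via C2 aryllithium 3 (not isolated)
Conditions: n-BuLi, THF, 0 °C; I2, −78 °C → rt
Reagents that add atoms: iodine, [I][I]
Why: Directed ortho-metalation should remove the C2 hydrogen, the only one flanked by two coordinating oxygen groups (the O1 acetal and the O3 methoxy group), and iodinolysis of the aryllithium fixes the halogen there.

Step 3
Reactants: 4 2-iodo-3,4-dimethoxy-1-(methoxymethoxy)benzene
Product: 5 2-iodo-3,4-dimethoxyphenol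
Conditions: HCl (cat.), MeOH, 45 °C
Reagents that add atoms: none
Why: Acid-catalysed acetal exchange with methanol removes the methoxymethyl group under conditions that leave aryl methyl ethers and the aryl iodide untouched.

Step 4
Reactants: 5 2-iodo-3,4-dimethoxyphenol; 6 4-chlorobenzenesulfonyl chloride
Product: 7 2-iodo-3,4-dimethoxyphenyl 4-chlorobenzenesulfonate
Conditions: Et3N, CH2Cl2, 0 °C → rt
Reagents that add atoms: none
Why: O-sulfonylation of the phenol gives an electron-poor arenesulfonate that survives a cold Grignard reagent yet leaves readily from C1 once C2 carries magnesium.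

Step 5
Reactants: 8 (chloromethyl)isopropoxydimethylsilane
Product: 9 (isopropoxydimethylsilyl)methylmagnesium chloride (THF solution, titrated and used as such)
Conditions: Mg turnings, BrCH2CH2Br (cat.), THF, rt → 65 °C
Reagents that add atoms: magnesium, [Mg]
Why: Grignard formation by insertion of magnesium into the C–Cl bond gives the established hydroxymethyl anion equivalent, whose bulky isopropoxy group shields silicon from self-attack.

Step 6
Reactants: 7 2-iodo-3,4-dimethoxyphenyl 4-chlorobenzenesulfonate; 9 (isopropoxydimethylsilyl)methylmagnesium chloride; 10 1,2-dibromotetrachloroethane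
Product: 14 (2-bromo-3,4-dimethoxybenzyl)(isopropoxy)dimethylsilane, via magnesiated sulfonate 11 (not isolated), via 3,4-dimethoxybenzyne 12 (not isolated), via C2 arylmagnesium chloride 13 (not isolated)
Conditions: i-PrMgCl (1.05 equiv), THF, −78 °C; 9 (3 equiv), −78 °C → rt; 10 (4.5 equiv), −20 °C → rt; neutral work-up
Reagents that add atoms: none
Why: Iodine–magnesium exchange at C2 should be complete at −78 °C, where 11 persists, so hardly any i-PrMgCl is left when 9 is added, and on warming above about −20 °C 11 expels the arenesulfonate from C1 and releases aryne 12 (C1≡C2). The closest known reaction type is carbomagnesiation of arynes generated from 2-magnesiated aryl sulfonates followed by electrophilic quench of the new arylmagnesium, applied here with a silylmethyl Grignard reagent as the carbon nucleophile. The step needs carbon at C1 and bromine at C2, which the inductively withdrawing C3 methoxy group secures by distorting the aryne so that C1 is the more electrophilic terminus and by placing the developing charge at C2 next to an oxygen that also chelates magnesium in 13, while C6 carries only hydrogen and exerts no counter-bias. A threefold excess of 9 should outrun capture of 12 by the hindered arylmagnesium species 11 and 13. BrCCl2CCl2Br, taken in excess over all C–Mg bonds, transfers Br+ to C2 with loss of tetrachloroethene, and the isopropoxy group keeps silicon from being attacked by the organomagnesium species. No ring is closed and no stereocentre is created.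

Step 7
Reactants: 14 (2-bromo-3,4-dimethoxybenzyl)(isopropoxy)dimethylsilane
Product: 15 (2-bromo-3,4-dimethoxyphenyl)methanol
Conditions: 30% H2O2, KF, KHCO3, THF–MeOH, rt
Reagents that add atoms: hydrogen peroxide, OO
Why: Tamao oxidation of the alkoxysilane moves the benzyl group from hypervalent silicon to peroxide oxygen and so turns C7–Si into C7–O7 without touching the aryl bromide or the ethers.

Step 8
Reactants: 15 (2-bromo-3,4-dimethoxyphenyl)methanol
Product: 16 2-bromo-3,4-dimethoxybenzaldehyde
Conditions: MnO2 (activated, excess), CH2Cl2, rt
Reagents that add atoms: none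
Why: MnO2 oxidation of a benzylic alcohol stops at the aldehyde, and the carbonyl group shuts off benzylic ionisation, quinone methide formation and ipso attack at C1 during the boron halide and bromine steps that follow.

Step 9
Reactants: 16 2-bromo-3,4-dimethoxybenzaldehyde
Product: 18 2-bromo-3-hydroxy-4-methoxybenzaldehyde, via aryloxydichloroborane 17 (not isolated)
Conditions: BCl3 (2.5 equiv), CH2Cl2, −20 °C → rt; H2O
Reagents that add atoms: none
Why: Regioselective BCl3 cleavage of a hindered aryl methyl ether should unmask only O3, because the O3 methoxy group, twisted out of conjugation between C2–Br and the O4 methoxy group, is the better Lewis base, while the O4 methoxy group is tied up in conjugation with the para formyl group.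

Step 10
Reactants: 18 2-bromo-3-hydroxy-4-methoxybenzaldehyde
Product: 19 2,5,6-tribromo-3-hydroxy-4-methoxybenzaldehyde
Conditions: Br2 (3 equiv), FeBr3 (5 mol %), AcOH, rt → 70 °C
Reagents that add atoms: bromine, BrBr
Why: In this electrophilic aromatic bromination O3–H sends the first bromine to its para position C6, and the last open position C5 is ortho to the O4 methoxy group and meta to the formyl group, so both directors agree and the Lewis acid and heat serve this slower second substitution.

Step 11
Reactants: 19 2,5,6-tribromo-3-hydroxy-4-methoxybenzaldehyde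
Product: 20 2,4,5-tribromo-3-formyl-6-methoxyphenyl methanesulfonate (O3 mesylate)
Conditions: MsCl, Et3N, CH2Cl2, 0 °C
Reagents that add atoms: methanesulfonyl chloride, CS(=O)(=O)Cl
Why: O-mesylation gives a phenol mask that withstands BBr3, borohydride and SO3·pyridine and, unlike an acyl or silyl group, should not migrate to the neighbouring O4 once that oxygen is free.

Step 12
Reactants: 20 2,4,5-tribromo-3-formyl-6-methoxyphenyl methanesulfonate
Product: 22 2,4,5-tribromo-3-formyl-6-hydroxyphenyl methanesulfonate (O4–H free), via aryloxydibromoborane 21 (not isolated)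
Conditions: BBr3 (3 equiv), CH2Cl2, −78 °C → rt; H2O
Reagents that add atoms: none
Why: Lewis acid ether cleavage with BBr3 removes the last methyl group from O4, and aryl sulfonates, aryl bromides and deactivated benzaldehydes are routinely carried through this reaction.

Step 13
Reactants: 22 2,4,5-tribromo-3-formyl-6-hydroxyphenyl methanesulfonate
Product: 23 2,3,5-tribromo-4-formyl-6-(methanesulfonyloxy)phenyl hydrogen sulfate
Conditions: SO3·pyridine (4 equiv), DMF–pyridine, rt → 40 °C
Reagents that add atoms: sulfur trioxide pyridine complex, O=S(=O)([O-])[n+]1ccccc1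
Why: With O3 masked and C7 still a carbonyl carbon, O4–H is the only hydroxyl group, so O-sulfation with an SO3 amine complex can only give the C4 aryl sulfate, and no para-quinone methide can form because C7 bears no leaving group.

Step 14
Reactants: 23 2,3,5-tribromo-4-formyl-6-(methanesulfonyloxy)phenyl hydrogen sulfate
Product: 24 2,3,5-tribromo-4-(hydroxymethyl)-6-(methanesulfonyloxy)phenyl hydrogen sulfate
Conditions: NaBH4, MeOH–H2O, 0 °C
Reagents that add atoms: none
Why: Borohydride reduction of the aldehyde tolerates the aryl sulfate, the aryl mesylate and the aryl bromides, and the benzylic alcohol formed cannot ionise to a quinone methide because O4 is already capped.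

Step 15
Reactants: 24 2,3,5-tribromo-4-(hydroxymethyl)-6-(methanesulfonyloxy)phenyl hydrogen sulfate
Product: 26 2,3,5-tribromo-6-hydroxy-4-[(sulfooxy)methyl]phenyl hydrogen sulfate (target CNP0213554.0), via mesylated bis-sulfate 25 (not isolated)
Conditions: SO3·pyridine (3 equiv), DMF, rt; then 1 M NaOH, 0 °C → rt; HCl to pH 7; C18 desalting, Dowex 50W (H+ form), 5 °C
Reagents that add atoms: sulfur trioxide pyridine complex, O=S(=O)([O-])[n+]1ccccc1
Why: O-sulfation of the only free hydroxyl group (O7) is followed in the same flask by hydroxide cleavage of the aryl mesylate, an elimination–addition that should be fast for so acidic a phenol, whereas sulfate monoester anions resist hydroxide at this temperature.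

Compound list
1 | 3,4-dimethoxyphenol | COc1ccc(O)cc1OC | starting material
2 | 1,2-dimethoxy-4-(methoxymethoxy)benzene | COCOc1ccc(OC)c(OC)c1 | intermediate
3 | [2,3-dimethoxy-6-(methoxymethoxy)phenyl]lithium | COCOc1ccc(OC)c(OC)c1[Li] | intermediate
4 | 2-iodo-3,4-dimethoxy-1-(methoxymethoxy)benzene | COCOc1ccc(OC)c(OC)c1I | intermediate
5 | 2-iodo-3,4-dimethoxyphenol | Oc1ccc(OC)c(OC)c1I | intermediate
6 | 4-chlorobenzenesulfonyl chloride | O=S(=O)(Cl)c1ccc(Cl)cc1 | starting material
7 | 2-iodo-3,4-dimethoxyphenyl 4-chlorobenzenesulfonate | COc1ccc(OS(=O)(=O)c2ccc(Cl)cc2)c(I)c1OC | intermediate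
8 | (chloromethyl)isopropoxydimethylsilane | CC(C)O[Si](C)(C)CCl | starting material
9 | (isopropoxydimethylsilyl)methylmagnesium chloride | CC(C)O[Si](C)(C)C[Mg]Cl | intermediate
10 | 1,2-dibromotetrachloroethane | BrC(Cl)(Cl)C(Cl)(Cl)Br | starting material
11 | 2-(chloromagnesio)-3,4-dimethoxyphenyl 4-chlorobenzenesulfonate | COc1ccc(OS(=O)(=O)c2ccc(Cl)cc2)c([Mg]Cl)c1OC | intermediate
12 | 3,4-dimethoxybenzyne (1,2-didehydro-3,4-dimethoxybenzene) | COC1=C(OC)C=CC#C1 | intermediate
13 | {6-[(isopropoxydimethylsilyl)methyl]-2,3-dimethoxyphenyl}magnesium chloride | COc1ccc(C[Si](C)(C)OC(C)C)c([Mg]Cl)c1OC | intermediate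
14 | (2-bromo-3,4-dimethoxybenzyl)(isopropoxy)dimethylsilane | COc1ccc(C[Si](C)(C)OC(C)C)c(Br)c1OC | intermediate
15 | (2-bromo-3,4-dimethoxyphenyl)methanol | COc1ccc(CO)c(Br)c1OC | intermediate
16 | 2-bromo-3,4-dimethoxybenzaldehyde | COc1ccc(C=O)c(Br)c1OC | intermediate
17 | (2-bromo-3-formyl-6-methoxyphenoxy)dichloroborane | COc1ccc(C=O)c(Br)c1OB(Cl)Cl | intermediate
18 | 2-bromo-3-hydroxy-4-methoxybenzaldehyde | COc1ccc(C=O)c(Br)c1O | intermediate
19 | 2,5,6-tribromo-3-hydroxy-4-methoxybenzaldehyde | COc1c(Br)c(Br)c(C=O)c(Br)c1O | intermediate
20 | 2,4,5-tribromo-3-formyl-6-methoxyphenyl methanesulfonate | COc1c(Br)c(Br)c(C=O)c(Br)c1OS(C)(=O)=O | intermediate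
21 | dibromo[2,3,5-tribromo-4-formyl-6-(methanesulfonyloxy)phenoxy]borane | O=Cc1c(Br)c(OS(C)(=O)=O)c(OB(Br)Br)c(Br)c1Br | intermediate
22 | 2,4,5-tribromo-3-formyl-6-hydroxyphenyl methanesulfonate | Oc1c(Br)c(Br)c(C=O)c(Br)c1OS(C)(=O)=O | intermediate
23 | 2,3,5-tribromo-4-formyl-6-(methanesulfonyloxy)phenyl hydrogen sulfate | O=Cc1c(Br)c(OS(C)(=O)=O)c(OS(=O)(=O)O)c(Br)c1Br | intermediate
24 | 2,3,5-tribromo-4-(hydroxymethyl)-6-(methanesulfonyloxy)phenyl hydrogen sulfate | OCc1c(Br)c(OS(C)(=O)=O)c(OS(=O)(=O)O)c(Br)c1Br | intermediate
25 | 2,3,5-tribromo-6-(methanesulfonyloxy)-4-[(sulfooxy)methyl]phenyl hydrogen sulfate | O=S(=O)(O)OCc1c(Br)c(OS(C)(=O)=O)c(OS(=O)(=O)O)c(Br)c1Br | intermediate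
26 | 2,3,5-tribromo-6-hydroxy-4-[(sulfooxy)methyl]phenyl hydrogen sulfate (CNP0213554.0) | O=S(=O)(O)OCc1c(Br)c(O)c(OS(=O)(=O)O)c(Br)c1Br | target

Total step count: 15 (step 5 is a one-step side branch). Longest linear sequence: 14 (steps 1–4 and 6–15).

Steps most likely to fail

Risk 1 (step 6). The bulky, weakly nucleophilic silylmethyl Grignard reagent may add slowly. The aryne would then be consumed by the arylmagnesium species in the flask or by residual i-PrMgCl, and incomplete bromine transfer would leave protonated material after work-up. The fallback sets out from 7 and brings in C7 as the inner carbon of a vinyl group.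
- The same exchange and elimination are run with vinylmagnesium bromide, an sp2 Grignard reagent of the class known to add to arynes.
- This should give (6-ethenyl-2,3-dimethoxyphenyl)magnesium bromide F1, which 10 brominates to 2-bromo-1-ethenyl-3,4-dimethoxybenzene F2.
- Ozonolysis (O3, CH2Cl2–MeOH, −78 °C; Me2S) trims the vinyl group to the formyl group.
- The fallback comes back to the route at 16, bypassing 14 and 15.

Risk 2 (step 10). The reaction may stall after the first bromination, because C5 is activated only by an ortho methoxy group on an already electron-poor ring. Forcing conditions could cause ipso attack with loss of the formyl group. The fallback sets out from 18 and postpones the C5 bromination until O4–H can direct it.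
- One equivalent of Br2 in AcOH at rt should give 2,6-dibromo-3-hydroxy-4-methoxybenzaldehyde F3.
- MsCl and Et3N convert it into 2,4-dibromo-3-formyl-6-methoxyphenyl methanesulfonate F4.
- BBr3 gives the aryloxydibromoborane F5, and water then liberates 2,4-dibromo-3-formyl-6-hydroxyphenyl methanesulfonate F6.
- The free O4–H then directs Br2 (AcOH, rt) to its only open ortho position, C5.
- The fallback comes back to the route at 22.

Risk 3 (step 15). The benzylic sulfate may be displaced or hydrolysed while hydroxide cleaves the mesylate, or the mesylate may cleave sluggishly next to the anionic sulfate. The fallback sets out from 24 and reverses the order of the two operations.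
- 1 M NaOH removes the mesylate first, when no benzylic sulfate is present, to give 2,3,5-tribromo-6-hydroxy-4-(hydroxymethyl)phenyl hydrogen sulfate F7.
- The primary alcohol is then sulfated chemoselectively with about 1.2 equiv of SO3·pyridine in DMF at 0 °C.
- This relies on the low reactivity of O3–H, which is wedged between C2–Br and the anionic O4 sulfate.
- The fallback comes back to the route at 26.

Further compounds
F1 | step 6 | (6-ethenyl-2,3-dimethoxyphenyl)magnesium bromide | C=Cc1ccc(OC)c(OC)c1[Mg]Br
F2 | step 6 | 2-bromo-1-ethenyl-3,4-dimethoxybenzene | C=Cc1ccc(OC)c(OC)c1Br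
F3 | step 10 | 2,6-dibromo-3-hydroxy-4-methoxybenzaldehyde | COc1cc(Br)c(C=O)c(Br)c1O
F4 | step 10 | 2,4-dibromo-3-formyl-6-methoxyphenyl methanesulfonate | COc1cc(Br)c(C=O)c(Br)c1OS(C)(=O)=O
F5 | step 10 | dibromo[3,5-dibromo-4-formyl-2-(methanesulfonyloxy)phenoxy]borane | O=Cc1c(Br)c(OS(C)(=O)=O)c(OB(Br)Br)cc1Br
F6 | step 10 | 2,4-dibromo-3-formyl-6-hydroxyphenyl methanesulfonate | O=Cc1c(Br)c(OS(C)(=O)=O)c(O)cc1Br
F7 | step 15 | 2,3,5-tribromo-6-hydroxy-4-(hydroxymethyl)phenyl hydrogen sulfate | OCc1c(Br)c(O)c(OS(=O)(=O)O)c(Br)c1Br
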